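## Analysis of the target

Artoflavanone is a (2S)-flavanone. Ring A (C4a, C5, C6, C7, C8, C8a) is a fully differentiated phloroglucinol ring with a free, carbonyl-chelated 5-OH, a 3-methylbut-2-enyl (prenyl) group on C6 and a 7-OMe. Ring C (O1, C2, C3, C4, C4a, C8a) is a 2,3-dihydro-4H-pyran-4-one, and ring B is a 3,4,5-trimethoxyphenyl group on C2.

The only stereocentre is C2. It is benzylic, bound to O1 and β to the C4 ketone, so base or heat can racemize it by retro-oxa-Michael opening to the 2'-hydroxychalcone. It must therefore be set late and under near-neutral conditions.

The prenyl olefin excludes hydrogenation and strong acid, which would close it onto the 5-OH. The four aryl methyl ethers exclude strong Lewis acids.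

Two things make the synthesis hard. The first is regiochemistry on ring A: C6 and C8 are both flanked by oxygen and hard to tell apart, and O5 and O1 derive from equivalent phenols of any phloroglucinol precursor. The second is enantiocontrol at a labile centre.

The feature the route exploits is the C2–C1' bond between C2 of ring C and ring B. Ring C is the dihydro form of a flat 4H-pyran-4-one. The target is therefore the product of adding the ring B aryl group across C2=C3 of an achiral 6-prenylchromone. One enantioselective, dearomatizing 1,4-arylation then forms the C2–C1' bond, joins the two halves and sets the only stereocentre.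

## Retrosynthetic reasoning

**C2–C1' bond (12 ⇒ 10 + 11).** The bond between the stereocentre and ring B is cut. This removes ring B and the stereocentre together and leaves the planar, achiral chromone 10 and the boronic acid 11. The forward reaction is a catalyst-controlled enantioselective 1,4-addition of the aryl group of 11 to C2 of 10. It must tolerate the prenyl olefin and the chelated 5-OH, and it must avoid ring opening of the metal enolate. It is placed last so that C2 never meets base or heat after it is formed. For the same reason the prenyl group is installed before this step and not after it.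

**Prenyl olefin (10 ⇒ 8 + 9).** The trisubstituted C=C of the side chain is cut by cross-metathesis logic. A prenyl group cannot be delivered to C6 by a simple [3,3] shift without a tertiary ether or allylic inversion, but an allyl group can. Exchanging the terminal CH2 of 8 for the isopropylidene unit of 9 then completes the side chain under neutral conditions.

**C6–C1'' bond (8 ⇒ 6, through 7).** The bond between C6 and the side chain is traced back to an O5-allyl ether by an aromatic Claisen rearrangement. This is where the C6/C8 problem is solved by mechanism: the [3,3] shift from O5 can only deliver carbon productively to the hydrogen-bearing ortho position, C6. A shorter halogenation/cross-coupling route to 10 is conceivable. It rests on two regiochemical preferences instead of one mechanistic certainty, so it is kept as a fallback.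

**Ring C (6 ⇒ 3 + 4, through 5).** O1–C2 and C2–C3 are cut, so that C2 comes from the one-carbon reagent 4 and the remaining atoms from the acetophenone 3. In 3 only one phenol is free, so the pyranone can close only on that oxygen. The allylated oxygen therefore becomes O5, and the O1/O5 ambiguity is removed without a protecting group.

**O5–allyl bond (3 ⇒ 1 + 2).** Mono-allylation of the two equivalent phenols of 1 with 2 desymmetrizes ring A. The 7-OMe is already present in 1, so no selective methylation is needed.

## Alternatives that were turned down

**Alternative 1:** the textbook O1–C2 disconnection.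
- Disconnection and key step: chalcone A1, made by Claisen–Schmidt condensation of a C-prenylated derivative of 1 with the ring B aldehyde, would be closed by an enantioselective intramolecular oxa-Michael addition (6-endo-trig) under a bifunctional amine–thiourea catalyst.
- Reason for rejection: A1 carries two phenols ortho to the ketone. Closure through the one next to the prenyl group gives the 8-prenyl regioisomer A2, and closure through the other gives the target. Nothing in the catalyst tells them apart, and a protecting group would require the same two hydroxyls to be distinguished earlier.
- Further weaknesses: the oxa-Michael addition of a 2'-hydroxychalcone without an activating group on the α-carbon is reversible and has a racemic base-mediated background, which is the pathway that racemizes the product. Regioselective C-prenylation of 1 is unsolved. The sequence of prenylation, protection, condensation, deprotection and cyclization is longer than the chosen route.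

**Alternative 2:** enantioselective reduction of a flavone.
- Disconnection and key step: the C2–H bond is cut, leading to flavone A3, which would be built by a Baker–Venkataraman sequence. The stereocentre would be set by asymmetric hydrogenation or chiral copper hydride 1,4-reduction of C2=C3.
- Reason for rejection: the C2=C3 bond of A3 is a β,β-disubstituted vinylogous ester conjugated to an electron-rich aryl group, so it is a poor hydride acceptor. Conditions forcing enough to reduce it threaten over-reduction at C4 and, under hydrogen, saturation of the prenyl olefin.
- Further weaknesses: A3 costs at least three more steps than chromone 10 (aroylation, rearrangement, cyclodehydration) and meets the same C6/C8 question. The stereo-defining step is a functional-group reduction that forms no skeletal bond.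

**Alternative 3:** C2–O1 bond by invertive substitution.
- Disconnection and key step: the (R)-configured β-hydroxy ketone A4, from an enantioselective aldol reaction, would be closed by an intramolecular Mitsunobu etherification with inversion.
- Reason for rejection: the carbinol carbon of A4 is benzylic to an electron-rich aryl group and β to a ketone. Dehydration to chalcone A1 and partial ionization would therefore compete with clean SN2 displacement and erode the configuration.
- Further weaknesses: the two ortho phenols again lead to A2 alongside the target. The aldol partner needs both phenols protected and then selectively freed.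

Key step: step 5

## Remarks on the chemistry (assumptions)

- Compound 1 (2',6'-dihydroxy-4'-methoxyacetophenone) and compounds 2, 4, 9 and 11 are taken as commercially available.
- The (S)-antipode of the bisphosphine in step 5 is assumed to deliver the aryl group to the Re face of C2 (O1 > C3 > H), by analogy with its sense of induction on cyclic enones. If a small test run shows the opposite sense, the (R)-antipode is used and nothing else changes.

## Route

Step 1
Reactants: 1 1-(2,6-dihydroxy-4-methoxyphenyl)ethan-1-one; 2 allyl bromide (3-bromoprop-1-ene)
Product: 3 1-[2-hydroxy-4-methoxy-6-(prop-2-en-1-yloxy)phenyl]ethan-1-one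
Conditions: allyl bromide (1.05 equiv), K2CO3 (1.1 equiv), acetone, reflux
Reagents that add atoms: allyl bromide (2), C=CCBr
Why: Williamson ether synthesis; the two phenols of 1 are equivalent, and after the first O-alkylation the remaining phenol is locked in a strong hydrogen bond to the ketone and is far less nucleophilic, so the monoether should predominate.

Step 2
Reactants: 3 1-[2-hydroxy-4-methoxy-6-(prop-2-en-1-yloxy)phenyl]ethan-1-one; 4 N,N-dimethylformamide dimethyl acetal
Product: 6 7-methoxy-5-(prop-2-en-1-yloxy)-4H-chromen-4-one, via enaminone 5 (not isolated)
Conditions: Me2NCH(OMe)2 (2 equiv), toluene, 95 °C; evaporate; then conc. aq HCl, CH2Cl2, 40 °C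
Reagents that add atoms: N,N-dimethylformamide dimethyl acetal (4), COC(OC)N(C)C
Why: Condensation of the acetyl methyl group with the amide acetal gives the (E)-enaminone 5, and acid then promotes intramolecular addition of the phenol to the enaminone β-carbon with loss of the amine (chromone synthesis by the enaminone method); only the free phenol can close, so the allyloxy group must end on C5.

Step 3
Reactants: 6 7-methoxy-5-(prop-2-en-1-yloxy)-4H-chromen-4-one
Product: 8 5-hydroxy-7-methoxy-6-(prop-2-en-1-yl)-4H-chromen-4-one, via Claisen dienone 7 (not isolated)
Conditions: N,N-diethylaniline, 200 °C, sealed tube, N2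
Reagents that add atoms: none
Why: Aromatic Claisen rearrangement; the [3,3] shift from O5 can deliver the allyl group productively only to C6, the one hydrogen-bearing position ortho to O5 (the other ortho position is C4a), and enolization of dienone 7, helped by the amine solvent, should give phenol 8 with the new C–C bond between the 5-OH and the 7-OMe.

Step 4
Reactants: 8 5-hydroxy-7-methoxy-6-(prop-2-en-1-yl)-4H-chromen-4-one; 9 2-methylbut-2-ene
Product: 10 5-hydroxy-7-methoxy-6-(3-methylbut-2-en-1-yl)-4H-chromen-4-one
Conditions: second-generation Grubbs catalyst (5 mol %), 2-methylbut-2-ene (large excess)/CH2Cl2, 40 °C, sealed tube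
Reagents that add atoms: 2-methylbut-2-ene (9), CC=C(C)C
Why: Olefin cross-metathesis of the terminal allyl group with excess 2-methylbut-2-ene exchanges the CH2 terminus for the isopropylidene unit with release of a volatile olefin; the electron-poor C2=C3 bond of the pyranone and the chelated phenol should not take part.

Step 5
Reactants: 10 5-hydroxy-7-methoxy-6-(3-methylbut-2-en-1-yl)-4H-chromen-4-one; 11 (3,4,5-trimethoxyphenyl)boronic acid
Product: 12 (2S)-5-hydroxy-7-methoxy-6-(3-methylbut-2-en-1-yl)-2-(3,4,5-trimethoxyphenyl)-2,3-dihydro-4H-chromen-4-one (artoflavanone)
Conditions: [RhCl(C2H4)2]2 (2 mol %), (S)-2,2'-bis[bis(3,4,5-trifluorophenyl)phosphino]-6,6'-dimethoxy-1,1'-biphenyl (4.4 mol %), 11 (3 equiv), aq KOH (10 mol %), toluene/H2O 10:1, 20 °C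
Reagents that add atoms: (3,4,5-trimethoxyphenyl)boronic acid (11), COc1cc(B(O)O)cc(OC)c1OC
Why: This is a Hayashi–Miyaura enantioselective 1,4-addition, and the closest known reaction type is the rhodium/atropisomeric bisphosphine-catalysed addition of arylboronic acids to 5,7-dioxygenated chromones to give flavanones. The hydroxorhodium–bisphosphine complex transmetalates with 11 to an aryl–rhodium species, which binds C2=C3 of 10 and inserts it so that the aryl group ends on C2 and rhodium on C3 as an oxa-π-allyl enolate; water protonates this enolate, releasing 12 and regenerating the hydroxo complex. The step closes no ring; it turns the planar pyranone ring C into the dihydro ring while forming the C2–C1' bond that joins ring B to the rest of the molecule. The substrate is flat and achiral, so the C2 stereocentre is set by the chiral pocket of the ligand alone, with aryl delivery to the Re face of C2 giving the (2S) configuration. The step needs 1,4- over 1,2-addition, which the aryl–rhodium species provides by inserting the unsubstituted, accessible C2=C3 bond, made more electrophilic by the 5-OH hydrogen bond to the C4 carbonyl. It needs chemoselectivity over the prenyl group, whose unactivated trisubstituted olefin should neither coordinate nor insert under monovalent rhodium at 20 °C. It needs single addition, which requires protonation of the rhodium enolate to outrun β-alkoxide elimination (ring opening to a chalcone that would take up a second aryl group); the electron-poor phosphine is chosen because it speeds transmetalation and insertion enough for the reaction to run at room temperature in the presence of water. Because this is the last step and runs near neutrality, the new stereocentre is never exposed to retro-oxa-Michael conditions.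

## Compound list

1 | 1-(2,6-dihydroxy-4-methoxyphenyl)ethan-1-one | CC(=O)c1c(O)cc(OC)cc1O | starting material
2 | allyl bromide | C=CCBr | starting material
3 | 1-[2-hydroxy-4-methoxy-6-(prop-2-en-1-yloxy)phenyl]ethan-1-one | CC(=O)c1c(O)cc(OC)cc1OCC=C | intermediate
4 | N,N-dimethylformamide dimethyl acetal | COC(OC)N(C)C | starting material
5 | (E)-3-(dimethylamino)-1-[2-hydroxy-4-methoxy-6-(prop-2-en-1-yloxy)phenyl]prop-2-en-1-one | CN(C)/C=C/C(=O)c1c(O)cc(OC)cc1OCC=C | intermediate (not isolated)
6 | 7-methoxy-5-(prop-2-en-1-yloxy)-4H-chromen-4-one | C=CCOc1cc(OC)cc2occc(=O)c12 | intermediate
7 | 7-methoxy-6-(prop-2-en-1-yl)-4H-chromene-4,5(6H)-dione (racemic) | C=CCC1C(=O)C2=C(OC=CC2=O)C=C1OC | intermediate (not isolated)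
8 | 5-hydroxy-7-methoxy-6-(prop-2-en-1-yl)-4H-chromen-4-one | C=CCc1c(OC)cc2occc(=O)c2c1O | intermediate
9 | 2-methylbut-2-ene | CC=C(C)C | starting material
10 | 5-hydroxy-7-methoxy-6-(3-methylbut-2-en-1-yl)-4H-chromen-4-one | CC(C)=CCc1c(OC)cc2occc(=O)c2c1O | intermediate
11 | (3,4,5-trimethoxyphenyl)boronic acid | COc1cc(B(O)O)cc(OC)c1OC | starting material
12 | (2S)-5-hydroxy-7-methoxy-6-(3-methylbut-2-en-1-yl)-2-(3,4,5-trimethoxyphenyl)-2,3-dihydro-4H-chromen-4-one (artoflavanone) | COc1cc2c(c(O)c1CC=C(C)C)C(=O)C[C@@H](c1cc(OC)c(OC)c(OC)c1)O2 | target

## Step count and risk assessment

Total step count: 5. Longest linear sequence: 5 steps (1 → 3 → 6 → 8 → 10 → 12).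

**Step 5 (key step).**
- What may go wrong: ring opening of the rhodium enolate by β-alkoxide elimination followed by a second aryl transfer; sequestration of the catalyst by the chelating 5-hydroxy-4-oxo unit; protodeboronation of the electron-rich boronic acid before transmetalation; insufficient facial discrimination on a chromone that carries two ortho substituents around C5.
- Fallback (resolution in place of asymmetric catalysis), from 10 back to 12: the aryl group of 11 is added without stereocontrol using Pd(OCOCF3)2/2,2'-bipyridine in an aqueous medium at 60 °C, a conjugate addition by divalent palladium. This should give racemic 5-hydroxy-7-methoxy-6-(3-methylbut-2-en-1-yl)-2-(3,4,5-trimethoxyphenyl)-2,3-dihydro-4H-chromen-4-one F1.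
- F1 is then resolved kinetically by Noyori asymmetric transfer hydrogenation with RuCl(p-cymene)[(R,R)-TsNCH(Ph)CH(Ph)NH2] and HCO2H/Et3N, stopped near half conversion. This catalyst antipode is expected to reduce the (2R)-enantiomer faster, giving (2R,4R)-7-methoxy-6-(3-methylbut-2-en-1-yl)-2-(3,4,5-trimethoxyphenyl)-3,4-dihydro-2H-chromene-4,5-diol F2, which is removed by chromatography. The unreduced ketone is 12. The prenyl olefin is inert to transfer hydrogenation.

**Step 3.**
- What may go wrong: onward Cope migration of the allyl group from C6 to C8 in dienone 7 before enolization (the para-Claisen pathway); thermal closure of the newly formed o-allylphenol onto its own olefin; slow degradation of the pyranone at 200 °C.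
- Fallback (halogenation and cross-coupling in place of a sigmatropic shift), from 6 back to 10, which also bypasses step 4: the allyl ether is cleaved with Pd(PPh3)4 (cat.) and morpholine in THF to give 5-hydroxy-7-methoxy-4H-chromen-4-one F3.
- F3 is iodinated ortho to the free phenol with benzyltrimethylammonium dichloroiodate and CaCO3 in CH2Cl2/MeOH at room temperature, to give 5-hydroxy-6-iodo-7-methoxy-4H-chromen-4-one F4.
- Stille coupling of F4 with tributyl(3-methylbut-2-en-1-yl)stannane (Pd(PPh3)4, DMF, 90 °C) should deliver 10.

**Step 2.**
- What may go wrong: O-methylation of the chelated phenol by the amide acetal; incomplete condensation at the acetyl group, which is flanked by two ortho substituents and twisted out of conjugation.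
- Fallback (enolate formylation in place of enaminone formation), from 3 back to 6: crossed Claisen condensation of 3 with ethyl formate (NaH, THF, 0 °C to room temperature) and acidic work-up should give the cyclic hemiacetal 2-hydroxy-7-methoxy-5-(prop-2-en-1-yloxy)-2,3-dihydro-4H-chromen-4-one F5. Dehydration with TsOH in toluene at 80 °C gives 6.

**Step 4.**
- What may go wrong: incomplete conversion; homodimerization of the allyl arene; transfer of the ethylidene terminus of 9 in place of the isopropylidene terminus, leading to a chain shorter by one methyl group.
- Fallback (oxidative cleavage and olefination in place of metathesis), from 8 back to 10: Lemieux–Johnson oxidation (OsO4 cat., NaIO4, 2,6-lutidine, dioxane/H2O) should give (5-hydroxy-7-methoxy-4-oxo-4H-chromen-6-yl)acetaldehyde F6.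
- Wittig olefination of F6 with isopropylidenetriphenylphosphorane gives 10. The ylide is made from isopropyltriphenylphosphonium iodide and n-BuLi and used in more than two equivalents (THF, −78 to 0 °C). The first equivalent forms the phenoxide, which also shields the pyranone from conjugate attack.

## Further compounds

F1 | step 5 | racemic 5-hydroxy-7-methoxy-6-(3-methylbut-2-en-1-yl)-2-(3,4,5-trimethoxyphenyl)-2,3-dihydro-4H-chromen-4-one | COc1cc2c(c(O)c1CC=C(C)C)C(=O)CC(c1cc(OC)c(OC)c(OC)c1)O2
F2 | step 5 | (2R,4R)-7-methoxy-6-(3-methylbut-2-en-1-yl)-2-(3,4,5-trimethoxyphenyl)-3,4-dihydro-2H-chromene-4,5-diol | COc1cc2c(c(O)c1CC=C(C)C)[C@H](O)C[C@H](c1cc(OC)c(OC)c(OC)c1)O2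
F3 | step 3 | 5-hydroxy-7-methoxy-4H-chromen-4-one | COc1cc(O)c2c(c1)occc2=O
F4 | step 3 | 5-hydroxy-6-iodo-7-methoxy-4H-chromen-4-one | COc1cc2occc(=O)c2c(O)c1I
F5 | step 2 | 2-hydroxy-7-methoxy-5-(prop-2-en-1-yloxy)-2,3-dihydro-4H-chromen-4-one (racemic) | C=CCOc1cc(OC)cc2OC(O)CC(=O)c12
F6 | step 4 | (5-hydroxy-7-methoxy-4-oxo-4H-chromen-6-yl)acetaldehyde | COc1cc2occc(=O)c2c(O)c1CC=O
A1 | alternative 1 | (E)-1-[2,6-dihydroxy-4-methoxy-3-(3-methylbut-2-en-1-yl)phenyl]-3-(3,4,5-trimethoxyphenyl)prop-2-en-1-one | COc1cc(O)c(C(=O)/C=C/c2cc(OC)c(OC)c(OC)c2)c(O)c1CC=C(C)C
A2 | alternative 1 | (2S)-5-hydroxy-7-methoxy-8-(3-methylbut-2-en-1-yl)-2-(3,4,5-trimethoxyphenyl)-2,3-dihydro-4H-chromen-4-one | COc1cc(O)c2c(c1CC=C(C)C)O[C@H](c1cc(OC)c(OC)c(OC)c1)CC2=O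
A3 | alternative 2 | 5-hydroxy-7-methoxy-6-(3-methylbut-2-en-1-yl)-2-(3,4,5-trimethoxyphenyl)-4H-chromen-4-one | COc1cc2oc(-c3cc(OC)c(OC)c(OC)c3)cc(=O)c2c(O)c1CC=C(C)C
A4 | alternative 3 | (3R)-1-[2,6-dihydroxy-4-methoxy-3-(3-methylbut-2-en-1-yl)phenyl]-3-hydroxy-3-(3,4,5-trimethoxyphenyl)propan-1-one | COc1cc(O)c(C(=O)C[C@@H](O)c2cc(OC)c(OC)c(OC)c2)c(O)c1CC=C(C)C
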